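- Moles per litre, not percent, show what these flasks can do, since partner is consumed as a reagent and more substrate than partner is charged in elm, birch and larch.

| setting | zeta | alpha | beta | elm | birch | larch |
|---|---|---|---|---|---|---|
| substrate | 0.12 M | 0.12 M | 0.12 M | 0.12 M | 0.12 M | 0.12 M |
| partner | 0.072 M | 0.072 M | 0.036 M | 0.0720 M | 0.0720 M | 0.0720 M |
| protic impurity | 0.017 M | 0.026 M | 0.012 M | 0.0120 M | 0.0120 M | 0.0120 M |
| capture agent | 0.012 M | 0.012 M | 0.012 M | 0.0120 M | 0.0120 M | 0.0120 M |
| temperature | 35 °C | 55 °C | 35 °C |  | 40 °C | 70 °C |
| remark | run made earlier | run made earlier | run made earlier | at 40 °C until 5.0 h, from then on at 70 °C |  |  |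
| time |  |  |  | 15 h | 15 h | 15 h |

| run | time / h | target / % | side product / % |
|---|---|---|---|
| zeta | 0.667 | 0 | 3 |
| zeta | 1.33 | 1 | 0 |
| zeta | 2.00 | 2 | 4 |
| zeta | 3.00 | 3 | 7 |
| zeta | 5.00 | 1 | 12 |
| zeta | 10.0 | 0 | 14 |
| alpha | 0.667 | 0 | 10 |
| alpha | 1.33 | 0 | 12 |
| alpha | 2.50 | 1 | 13 |
| alpha | 3.00 | 1 | 15 |
| alpha | 4.00 | 1 | 15 |
| alpha | 5.00 | 6 | 14 |
| beta | 0.667 | 1 | 3 |
| beta | 1.33 | 1 | 3 |
| beta | 2.50 | 0 | 0 |
| beta | 5.00 | 0 | 5 |
| beta | 10.0 | 0 | 4 |

(readings scatter by 1.5 percentage points)

* which flask leads in share of target in all that became target or side product or trapped intermediate ("all alike" within 1.5 percentage points) (elm / birch / larch / all alike)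
* share of target in all that became target or side product or trapped intermediate, elm
* share of target in all that became target or side product or trapped intermediate, birch
* share of target in all that became target or side product or trapped intermediate, larch

- the earlier runs were read with a standard deviation of 1.5 percentage points

- The alpha run looks contradictory: it is charged with 0.072 M of partner, yet its side product levels off near 15 % of substrate, or 0.0180 M, which is a quarter of that charge.
- The reckoning here clears this with two assumptions. Protic impurity removes one partner each, and each side product costs two partners. The second is suggested, not proven, by zeta against beta, two runs that differ in protic impurity as well: with half the partner, side product at 10.0 h reads 4 % against 14 %, a read ratio of 3.50, more than the ratio of the partner charges.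
- On these assumptions partner is the limiting reagent, and target is the remainder once partner is used up: charge minus impurity minus twice the side product. In alpha, that remainder is 0.0100 M, or 8.33 % of substrate, against a last target reading of 6 %.
- The carried quantity is the burn, the fraction of unquenched partner that ends in side product, read from alpha as 78.3 %.
- With trapped intermediate left out, a flask that has used its partner has a target share of (1 − burn)/(1 − burn/2), so this reckoning, which assumes that the burn read from alpha at 55 °C carries over, gives larch 35.7 % and puts elm nearby. It expects birch well below them; zeta, at 35 °C with the same partner charge, reads 0 % target at 10.0 h.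
- The forecast names larch, with elm 61 %, birch 30 % and larch 63 %, reasoning that “Partner caps total product near 0.072 M”; the reckoning here differs by charging two partners per side product.

    substrate + partner ⇌ intermediate A (K = 16.0 L mol⁻¹, k = 1.60 L mol⁻¹ h⁻¹, Ea = 86.0 kJ mol⁻¹, ΔH = −40.0 kJ mol⁻¹)
    intermediate A → intermediate B (k = 0.0540 h⁻¹, Ea = 101 kJ mol⁻¹)
    partner + intermediate A → side product (k = 15.0 L mol⁻¹ h⁻¹, Ea = 79.0 kJ mol⁻¹)
    intermediate B → target (k = 0.0360 h⁻¹, Ea = 107 kJ mol⁻¹)
    partner + protic impurity → quenched reagent (k = 11.0 L mol⁻¹ h⁻¹, Ea = 77.0 kJ mol⁻¹)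
    capture agent + intermediate A → trapped intermediate (k = 0.180 L mol⁻¹ h⁻¹, Ea = 72.0 kJ mol⁻¹)
    (constants at 40 °C)

- Larch leads at 32.4 %, ahead of elm at 28.4 % and birch at 4.60 %, and birch, left until 150 h, reaches 24.0 %. In larch, the burn is 80.3 %. A neighbour of larch charged with 0.018 M of partner forms 0.00815 M of quenched reagent, and its burn is 55.4 %, less than in larch, with a target share of 60.8 %.

The runs stem from a simulated flask on assumed constants, noise included.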